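**Strategy.** The route rests on disconnecting the hydroquinone ring into dimethyl squarate and a terminal alkyne. In the 2,5-dihydroxy-3,4-dimethoxyphenyl ring, C2'–C5' with their four oxygens are the squarate carbons; C1' (bearing the benzylic CH2) and C6'–H are the two alkyne carbons of a 5-propargylimidazole. Heating the acetylide–squarate adduct, a 4-alkynyl-4-hydroxy-2,3-dimethoxycyclobutenone, opens the four-membered ring to a ketene that bonds C2' to C1' and delivers the fully oxygenated benzoquinone in one operation, with no arene oxidation. The precursor already carries the complete 1-methyl-4-(4-methoxybenzyl)imidazole; its 2-amino group is masked as a 2,5-dimethylpyrrole and the tertiary hydroxyl is left free as the hydrogen donor.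

Key step: step 7

Remark: the stereocentre of 1 is carried nominally as (S) through compounds 2–8 and is destroyed when the imidazole forms, so its erosion is of no consequence; 4-methoxybenzylmagnesium chloride (THF solution) and 1-methylparabanic acid are taken as purchased materials.

**Step 1**
Reactants: 1 N-Boc-L-propargylglycine
Product: 2 N-Boc-N-methyl-L-propargylglycine
Conditions: NaH (2.5 equiv), MeI (excess), THF, 0 °C to rt; then cold 1 M HCl to pH 3
Reagents that add atoms: iodomethane, CI
Why: NaH forms the carboxylate–carbamate dianion and MeI alkylates only the carbamate nitrogen (standard N-methylation of a Boc amino acid), the terminal alkyne being metalated too slowly by NaH in THF to compete, and the stereocentre is simply inherited from 1.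

**Step 2**
Reactants: 2 N-Boc-N-methyl-L-propargylglycine
Product: 4 Weinreb amide tert-butyl N-[(2S)-1-[methoxy(methyl)amino]-1-oxopent-4-yn-2-yl]-N-methylcarbamate, via acyl imidazolide 3 (not isolated)
Conditions: CDI, CH2Cl2, rt; then MeNH(OMe)·HCl, rt
Reagents that add atoms: N,O-dimethylhydroxylamine hydrochloride, CNOC.Cl
Why: CDI activates the acid as acyl imidazolide 3, which acylates N,O-dimethylhydroxylamine (amide coupling to a Weinreb amide), the released imidazole serving as the base.

**Step 3**
Reactants: 4 Weinreb amide; 5 4-methoxybenzylmagnesium chloride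
Product: 6 tert-butyl N-[(3S)-1-(4-methoxyphenyl)-2-oxohex-5-yn-3-yl]-N-methylcarbamate
Conditions: 4-MeOC6H4CH2MgCl (3 equiv, THF), THF, −20 to 0 °C; sat. aq. NH4Cl at 0 °C
Reagents that add atoms: none
Why: Weinreb ketone synthesis, in which the benzylic Grignard reagent adds once to give a chelated tetrahedral intermediate that releases the ketone only on quench, while one sacrificial equivalent is consumed by the alkyne C–H, which is restored on protonation.

**Step 4**
Reactants: 6 N-Boc-N-methylamino ketone; 7 cyanamide
Product: 9 2-amino-4-(4-methoxybenzyl)-1-methyl-5-(prop-2-yn-1-yl)-1H-imidazole, via amino ketone hydrochloride 8 (not isolated)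
Conditions: 4 M HCl in dioxane, rt; concentrate; H2NCN (5 equiv), EtOH/H2O, pH 4.5 (aq. NaOH), 95 °C; then aq. NaOH to pH 10
Reagents that add atoms: none
Why: Acidolysis of the Boc group is followed by the classical 2-aminoimidazole synthesis from an α-amino ketone and cyanamide (amine addition to the nitrile, cyclodehydration of the guanidine onto the ketone, aromatisation), in which the N-methyl group fixes N1, the former α-carbon becomes C5 with its propargyl group and its stereocentre is erased.

**Step 5**
Reactants: 9 2-aminoimidazole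
Product: 10 2-(2,5-dimethyl-1H-pyrrol-1-yl)-4-(4-methoxybenzyl)-1-methyl-5-(prop-2-yn-1-yl)-1H-imidazole
Conditions: hexane-2,5-dione (1.5 equiv), TsOH·H2O (cat.), toluene, reflux, Dean–Stark
Reagents that add atoms: hexane-2,5-dione, CC(=O)CCC(C)=O
Why: Paal–Knorr condensation turns the only NH2 group into a base- and heat-stable 2,5-dimethylpyrrole, so no acidic or nucleophilic nitrogen is left for the organolithium, squarate and ketene stages, and the N1-methyl group rules out any ring-nitrogen participation.

**Step 6**
Reactants: 10 pyrrole-masked propargylimidazole; 11 dimethyl squarate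
Product: 13 racemic 4-hydroxy-2,3-dimethoxy-4-{3-[2-(2,5-dimethylpyrrol-1-yl)-4-(4-methoxybenzyl)-1-methylimidazol-5-yl]prop-1-yn-1-yl}cyclobut-2-en-1-one, via lithium acetylide 12 (not isolated)
Conditions: n-BuLi (1.0 equiv), THF, −78 °C; cannulate into 11 (1.2 equiv), THF, −78 °C; sat. aq. NH4Cl at −78 °C
Reagents that add atoms: none
Why: Kinetic lithiation of the terminal alkyne and 1,2-addition of the acetylide to one of the two equivalent carbonyls of the squarate ester is the standard entry to 4-alkynyl-4-hydroxycyclobutenones, and the new carbinol centre forms as a racemate that the next step destroys.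

**Step 7**
Reactants: 13 alkynylhydroxycyclobutenone
Product: 14 2,3-dimethoxy-5-{[2-(2,5-dimethylpyrrol-1-yl)-4-(4-methoxybenzyl)-1-methylimidazol-5-yl]methyl}-1,4-benzoquinone
Conditions: p-xylene (0.01 M, degassed), reflux (138 °C), argon
Reagents that add atoms: none
Why: Thermal four-electron conrotatory opening of the cyclobutenone, with the hydroxyl turning outward and the alkynyl group inward, gives a (2-alkynylethenyl)ketene. The ketene carbon (future C2') then bonds to the distal alkyne carbon (future C1', bearing the CH2) to give a six-membered diradical, and transfer of the hydroxyl hydrogen to the ring carbon radical (future C6') gives the quinone; this is the Moore cyclization of squarate-derived 4-alkynyl-4-hydroxycyclobutenones. The one ring formed is closed in the six-membered mode by this single C–C bond, and no stereocentre is created, the carbinol centre of 13 being lost. Two selectivities are needed: outward rotation of the hydroxyl, which the donor OH at the ring sp3 carbon secures, and six- over five-membered closure, which the sp3 CH2 on the alkyne terminus secures because it cannot stabilise the exocyclic vinyl radical that leads to an alkylidenecyclopentenedione. The pyrrole mask leaves no N–H to intercept the ketene, and high dilution suppresses bimolecular capture by the flanked imidazole N3.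

**Step 8**
Reactants: 14 benzoquinone
Product: 16 5-{[2-amino-4-(4-methoxybenzyl)-1-methyl-1H-imidazol-5-yl]methyl}-2,3-dimethoxybenzene-1,4-diol, via hydroquinone 15 (not isolated)
Conditions: aq. Na2S2O4, EtOAc, rt, argon; concentrate; NH2OH·HCl (20 equiv), EtOH/H2O 2:1 (degassed), reflux; then aq. NaHCO3 to pH 8 under argon
Reagents that add atoms: none
Why: Dithionite reduces the quinone first so that no carbonyl is left for oxime formation, and hydroxylamine then opens the 2,5-dimethylpyrrole to hexane-2,5-dione dioxime and the free amine (the standard cleavage of this protecting group), the mildly acidic medium keeping the electron-rich hydroquinone from autoxidation.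

**Step 9**
Reactants: 16 aminoimidazole hydroquinone; 17 1-methylparabanic acid
Product: 21 naamidine E, via silyl imidate 18 (not isolated), via bis-silyl ether 19 (not isolated), via bis-silyl naamidine E 20 (not isolated)
Conditions: 17 (3 equiv), BSA, MeCN, 80 °C; separately 16, BSA, MeCN, rt; combine, toluene, 110 °C, argon; then THF/H2O/AcOH, rt
Reagents that add atoms: none
Why: The O-silyl imidate 18 undergoes addition–elimination at C4 by the exocyclic 2-amino group (the established condensation of 2-aminoimidazoles to the naamidine-type dehydrohydantoin), while transient O-silylation protects both phenols and is removed on aqueous work-up.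

**Compound list**
1 | N-Boc-L-propargylglycine, (2S)-2-(tert-butoxycarbonylamino)pent-4-ynoic acid | CC(C)(C)OC(=O)N[C@@H](CC#C)C(=O)O | starting material
2 | N-Boc-N-methyl-L-propargylglycine | CC(C)(C)OC(=O)N(C)[C@@H](CC#C)C(=O)O | intermediate
3 | acyl imidazolide of 2, tert-butyl N-[(2S)-1-(imidazol-1-yl)-1-oxopent-4-yn-2-yl]-N-methylcarbamate | CC(C)(C)OC(=O)N(C)[C@@H](CC#C)C(=O)n1ccnc1 | intermediate (not isolated)
4 | Weinreb amide, tert-butyl N-[(2S)-1-[methoxy(methyl)amino]-1-oxopent-4-yn-2-yl]-N-methylcarbamate | CC(C)(C)OC(=O)N(C)[C@@H](CC#C)C(=O)N(C)OC | intermediate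
5 | 4-methoxybenzylmagnesium chloride | COc1ccc(C[Mg]Cl)cc1 | starting material
6 | tert-butyl N-[(3S)-1-(4-methoxyphenyl)-2-oxohex-5-yn-3-yl]-N-methylcarbamate | CC(C)(C)OC(=O)N(C)[C@@H](CC#C)C(=O)Cc1ccc(OC)cc1 | intermediate
7 | cyanamide | NC#N | starting material
8 | (3S)-1-(4-methoxyphenyl)-3-(methylamino)hex-5-yn-2-one hydrochloride | C[NH2+][C@@H](CC#C)C(=O)Cc1ccc(OC)cc1.[Cl-] | intermediate (not isolated)
9 | 2-amino-4-(4-methoxybenzyl)-1-methyl-5-(prop-2-yn-1-yl)-1H-imidazole | COc1ccc(Cc2nc(N)n(C)c2CC#C)cc1 | intermediate
10 | 2-(2,5-dimethyl-1H-pyrrol-1-yl)-4-(4-methoxybenzyl)-1-methyl-5-(prop-2-yn-1-yl)-1H-imidazole | COc1ccc(Cc2nc(-n3c(C)ccc3C)n(C)c2CC#C)cc1 | intermediate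
11 | dimethyl squarate, 3,4-dimethoxycyclobut-3-ene-1,2-dione | COC1=C(OC)C(=O)C1=O | starting material
12 | lithium acetylide of 10 | [Li]C#CCc1c(Cc2ccc(OC)cc2)nc(-n2c(C)ccc2C)n1C | intermediate (not isolated)
13 | racemic 4-hydroxy-2,3-dimethoxy-4-{3-[2-(2,5-dimethylpyrrol-1-yl)-4-(4-methoxybenzyl)-1-methylimidazol-5-yl]prop-1-yn-1-yl}cyclobut-2-en-1-one | COC1=C(OC)C(O)(C#CCc2c(Cc3ccc(OC)cc3)nc(-n3c(C)ccc3C)n2C)C1=O | intermediate (key-step precursor)
14 | 2,3-dimethoxy-5-{[2-(2,5-dimethylpyrrol-1-yl)-4-(4-methoxybenzyl)-1-methylimidazol-5-yl]methyl}cyclohexa-2,5-diene-1,4-dione | COC1=C(OC)C(=O)C(Cc2c(Cc3ccc(OC)cc3)nc(-n3c(C)ccc3C)n2C)=CC1=O | intermediate (key-step product)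
15 | 2,3-dimethoxy-5-{[2-(2,5-dimethylpyrrol-1-yl)-4-(4-methoxybenzyl)-1-methylimidazol-5-yl]methyl}benzene-1,4-diol | COc1c(OC)c(O)c(Cc2c(Cc3ccc(OC)cc3)nc(-n3c(C)ccc3C)n2C)cc1O | intermediate (not isolated)
16 | 5-{[2-amino-4-(4-methoxybenzyl)-1-methyl-1H-imidazol-5-yl]methyl}-2,3-dimethoxybenzene-1,4-diol | COc1c(OC)c(O)c(Cc2c(Cc3ccc(OC)cc3)nc(N)n2C)cc1O | intermediate
17 | 1-methylparabanic acid, 1-methylimidazolidine-2,4,5-trione | CN1C(=O)NC(=O)C1=O | starting material
18 | 1-methyl-4-(trimethylsilyloxy)-1H-imidazole-2,5-dione (O-silyl imidate of 17) | CN1C(=O)N=C(O[Si](C)(C)C)C1=O | intermediate (not isolated)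
19 | bis(trimethylsilyl) ether of 16 | COc1c(OC)c(O[Si](C)(C)C)c(Cc2c(Cc3ccc(OC)cc3)nc(N)n2C)cc1O[Si](C)(C)C | intermediate (not isolated)
20 | bis(trimethylsilyl) ether of naamidine E | COc1ccc(Cc2nc(NC3=NC(=O)N(C)C3=O)n(C)c2Cc2cc(O[Si](C)(C)C)c(OC)c(OC)c2O[Si](C)(C)C)cc1 | intermediate (not isolated)
21 | naamidine E | COc1ccc(Cc2nc(NC3=NC(=O)N(C)C3=O)n(C)c2Cc2cc(O)c(OC)c(OC)c2O)cc1 | target

**Step count.** Total: 9 steps. Longest linear sequence: 9 steps (1 to 21); all other inputs are purchased.

**Steps most likely to fail**

Step 7. The ketene may close onto the proximal alkyne carbon (five-membered ring), or the ketene or diradical may be captured by a second molecule, so that the quinone is formed inefficiently. The fallback sets out from 13. Semihydrogenation of the alkyne (H2, Pd/CaCO3 poisoned with Pb(OAc)2, quinoline, EtOAc, rt) should give the racemic (Z)-alkenylhydroxycyclobutenone F1. Heating F1 in toluene opens the ring to a dienylketene that closes by a concerted 6π electrocyclisation, for which no diradical and no five-membered alternative exist, and enolisation of the cyclohexadienone gives the hydroquinone directly. The route is rejoined at 15, which enters the hydroxylamine stage of step 8.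

Step 6. Metalation of the doubly activated CH2 between imidazole and alkyne may compete with terminal lithiation and lead to propargyl–allenyl isomerisation and a poor yield of adduct. The fallback sets out from 10 and generates the carbanion without any deprotonation. Radical hydrostannation (Bu3SnH, AIBN, toluene, 90 °C) should give the (E)-vinylstannane F2. Tin–lithium exchange (n-BuLi, THF, −78 °C) gives the (E)-alkenyllithium F3, which is added to 11 at −78 °C to give the racemic (E)-alkenylhydroxycyclobutenone F4. Thermolysis of F4 in toluene (ring opening, 6π electrocyclisation, enolisation) returns to the route at hydroquinone 15; a minor (Z)-stannane would converge on the same compound.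

Step 8. Slow opening of the hindered pyrrole may force prolonged heating, during which the hydroquinone is re-oxidised and the quinone is consumed by hydroxylamine. The fallback sets out from 14 and carries the hydroquinone through the unmasking as an oxidation-proof ether. Reductive benzylation (aq. Na2S2O4; then BnBr, K2CO3, DMF, argon) should give the bis(benzyl ether) F5. This tolerates forcing pyrrole cleavage (NH2OH·HCl, KOH, EtOH/H2O, reflux) to the aminoimidazole bis(benzyl ether) F6. Neutral hydrogenolysis (H2, Pd/C, EtOH) releases the hydroquinone just before the final condensation, and the route is rejoined at 16.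

**Further compounds**
F1 | step 7 | racemic 4-hydroxy-2,3-dimethoxy-4-{(1Z)-3-[2-(2,5-dimethylpyrrol-1-yl)-4-(4-methoxybenzyl)-1-methylimidazol-5-yl]prop-1-en-1-yl}cyclobut-2-en-1-one | COC1=C(OC)C(O)(/C=C\Cc2c(Cc3ccc(OC)cc3)nc(-n3c(C)ccc3C)n2C)C1=O
F2 | step 6 | 5-[(2E)-3-(tributylstannyl)prop-2-en-1-yl]-2-(2,5-dimethylpyrrol-1-yl)-4-(4-methoxybenzyl)-1-methylimidazole | CCCC[Sn](CCCC)(CCCC)/C=C/Cc1c(Cc2ccc(OC)cc2)nc(-n2c(C)ccc2C)n1C
F3 | step 6 | (E)-alkenyllithium from F2 | [Li]/C=C/Cc1c(Cc2ccc(OC)cc2)nc(-n2c(C)ccc2C)n1C
F4 | step 6 | racemic 4-hydroxy-2,3-dimethoxy-4-{(1E)-3-[2-(2,5-dimethylpyrrol-1-yl)-4-(4-methoxybenzyl)-1-methylimidazol-5-yl]prop-1-en-1-yl}cyclobut-2-en-1-one | COC1=C(OC)C(O)(/C=C/Cc2c(Cc3ccc(OC)cc3)nc(-n3c(C)ccc3C)n2C)C1=O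
F5 | step 8 | bis(benzyl ether) of 15 | COc1c(OC)c(OCc2ccccc2)c(Cc2c(Cc3ccc(OC)cc3)nc(-n3c(C)ccc3C)n2C)cc1OCc1ccccc1
F6 | step 8 | bis(benzyl ether) of 16 | COc1c(OC)c(OCc2ccccc2)c(Cc2c(Cc3ccc(OC)cc3)nc(N)n2C)cc1OCc1ccccc1
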